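**Plan**
- **Cuts:** The C4 ketone is traced back to a silyl-protected C4 carbinol. Ring C is then opened at the aryl ether bond C8a–O1. After that come C3–C4 (aldol) and the C8–CH2 bond of the prenyl group (aromatic Claisen).
- **Enabling feature:** O1 links the benzylic stereocentre C2 of ring C to C8a of ring A. C8a lies between C8 and C4a, is meta to both methoxy groups and begins as a phenol carbon. C2 can therefore be finished as a free carbinol while C8a is armed as an aryl triflate.
- **Forward order:** Ring A is bought complete as a salicylaldehyde and C8 is prenylated by way of the phenol oxygen. That oxygen becomes the leaving group, and the C2–C3 unit carrying ring B is joined at C4. Ring C closes last by palladium-catalysed C8a–O1 coupling, and two steps then restore the ketone.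
- **Stereochemistry:** C2, the only stereocentre of the target, is (R). It is set by an oxazaborolidine-catalysed ketone reduction, and no later step touches the C2–O bond. C4 travels as an epimer mixture and is erased by the last oxidation.

Key step: step 8

Remark: by the CIP rules (O1 > phenyl > C3 > H) the stereocentre in the target SMILES is (2R), and the route is laid out for this enantiomer. Flavanone numbering (O1, C2, C3, C4, C4a, C5–C8, C8a) is also applied to the open-chain precursors.

Step 1
Reactants: 1 2-hydroxy-4,6-dimethoxybenzaldehyde; 2 3-chloro-3-methylbut-1-yne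
Product: 3 2,4-dimethoxy-6-[(2-methylbut-3-yn-2-yl)oxy]benzaldehyde
Conditions: DBU, CuCl2·2H2O (cat.), MeCN, 0 °C to rt
Reagents that add atoms: none
Why: Copper-catalysed O-propargylation of a phenol with a tertiary propargylic chloride, which runs through an electrophilic copper allenylidene-type species and therefore also captures the chelated, weakly nucleophilic ortho-formyl phenoxide at oxygen under mild conditions.

Step 2
Reactants: 3 2,4-dimethoxy-6-[(2-methylbut-3-yn-2-yl)oxy]benzaldehyde
Product: 4 2,4-dimethoxy-6-[(2-methylbut-3-en-2-yl)oxy]benzaldehyde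
Conditions: H2 (1 atm), Pd/CaCO3 poisoned with Pb(OAc)2, quinoline, EtOAc, rt
Reagents that add atoms: none
Why: Lindlar-type semihydrogenation, in which the poisoned palladium surface should release the terminal alkene before it is reduced further and should leave the aldehyde and the tertiary aryl ether alone.

Step 3
Reactants: 4 2,4-dimethoxy-6-[(2-methylbut-3-en-2-yl)oxy]benzaldehyde
Product: 6 2-hydroxy-4,6-dimethoxy-3-(3-methylbut-2-en-1-yl)benzaldehyde, via Claisen dienone 5 (not isolated)
Conditions: PhNEt2, 130 °C
Reagents that add atoms: none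
Why: Aromatic Claisen rearrangement, a [3,3] shift that can end productively only at the one free ortho carbon (the future C8), turns the 1,1-dimethylallyl ether end for end into a prenyl group and is completed by tautomerisation of dienone 5 to the hydrogen-bonded phenol, the basic solvent holding back acid-induced loss of the allyl group.

Step 4
Reactants: 6 2-hydroxy-4,6-dimethoxy-3-(3-methylbut-2-en-1-yl)benzaldehyde
Product: 7 2-formyl-3,5-dimethoxy-6-(3-methylbut-2-en-1-yl)phenyl trifluoromethanesulfonate
Conditions: Tf2O, pyridine, CH2Cl2, 0 °C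
Reagents that add atoms: triflic anhydride, O=S(=O)(OS(=O)(=O)C(F)(F)F)C(F)(F)F
Why: O-Sulfonylation of a phenol with triflic anhydride and pyridine, a standard aryl triflate synthesis that is compatible with the aldehyde and the trisubstituted alkene and converts the phenol carbon (future C8a) into a site for oxidative addition.

Step 5
Reactants: 7 2-formyl-3,5-dimethoxy-6-(3-methylbut-2-en-1-yl)phenyl trifluoromethanesulfonate; 8 acetophenone
Product: 10 rac-2-(1-hydroxy-3-oxo-3-phenylpropyl)-3,5-dimethoxy-6-(3-methylbut-2-en-1-yl)phenyl trifluoromethanesulfonate, via lithium enolate 9 (not isolated)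
Conditions: 8, LiHMDS, THF, −78 °C; then 7, −78 °C; AcOH quench at −78 °C
Reagents that add atoms: none
Why: Kinetic lithium enolate aldol addition, in which the preformed enolate 9 should add to the aldehyde far faster than it attacks the sulfonate, the cold acid quench forestalls retro-aldol cleavage, dehydration and sulfonyl transfer, and the new C4 centre is deliberately racemic because step 10 removes it.

Step 6
Reactants: 10 rac-2-(1-hydroxy-3-oxo-3-phenylpropyl)-3,5-dimethoxy-6-(3-methylbut-2-en-1-yl)phenyl trifluoromethanesulfonate
Product: 11 rac-2-[1-(tert-butyldimethylsilyloxy)-3-oxo-3-phenylpropyl]-3,5-dimethoxy-6-(3-methylbut-2-en-1-yl)phenyl trifluoromethanesulfonate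
Conditions: TBSOTf, 2,6-lutidine, CH2Cl2, −78 to 0 °C
Reagents that add atoms: tert-butyldimethylsilyl triflate, CC(C)(C)[Si](C)(C)OS(=O)(=O)C(F)(F)F
Why: Silyl ether formation with a silyl triflate and a hindered pyridine base, reactive enough for the crowded benzylic hydroxyl at low temperature and needed so that no β-hydroxy ketone or free C4 hydroxyl is present when base and palladium are applied in step 8.

Step 7
Reactants: 11 rac-2-[1-(tert-butyldimethylsilyloxy)-3-oxo-3-phenylpropyl]-3,5-dimethoxy-6-(3-methylbut-2-en-1-yl)phenyl trifluoromethanesulfonate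
Product: 12 2-[(3R)-1-(tert-butyldimethylsilyloxy)-3-hydroxy-3-phenylpropyl]-3,5-dimethoxy-6-(3-methylbut-2-en-1-yl)phenyl trifluoromethanesulfonate (both epimers at the silyloxy carbon)
Conditions: (S)-2-methyl-CBS-oxazaborolidine (20 mol %), catecholborane, toluene, −78 °C; aqueous NaHCO3 work-up
Reagents that add atoms: none
Why: Corey–Bakshi–Shibata reduction, in which the ketone binds to the (S)-oxazaborolidine with phenyl as the large and the CH2 branch as the small substituent so that hydride reaches the Si face and gives the (R)-carbinol in both C4 series, while catecholborane at −78 °C should not hydroborate the prenyl alkene.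

Step 8
Reactants: 12 2-[(3R)-1-(tert-butyldimethylsilyloxy)-3-hydroxy-3-phenylpropyl]-3,5-dimethoxy-6-(3-methylbut-2-en-1-yl)phenyl trifluoromethanesulfonate
Product: 13 (2R)-4-(tert-butyldimethylsilyloxy)-5,7-dimethoxy-8-(3-methylbut-2-en-1-yl)flavan (both C4 epimers)
Conditions: Pd(OAc)2 (5 mol %), 2-(di-tert-butylphosphino)-1,1'-binaphthyl (7.5 mol %), Cs2CO3, toluene, 80 °C
Reagents that add atoms: none
Why: Zerovalent palladium formed from Pd(OAc)2 and the phosphine inserts into the C8a–OTf bond, the C2 hydroxyl binds to the cationic arylpalladium centre and is deprotonated there by Cs2CO3, and C–O reductive elimination from the seven-membered palladacycle (Pd, C8a, C4a, C4, C3, C2, O) makes C8a–O1. The closest known reaction type is the Buchwald–Hartwig intramolecular etherification of aryl halides and sulfonates bearing a pendant secondary alcohol, which converts enantioenriched carbinols into chromans without loss of optical purity. Ring C closes as a six-membered ring in a 6-exo sense, since the C8a–O bond to the sulfonate that breaks lies outside the new ring. No stereocentre is created, because only the O–H bond of the carbinol is exchanged, so the (R) configuration from step 7 appears unchanged at C2 and both C4 epimers enter the same C2 series. The selectivity needed is reductive elimination ahead of β-hydride elimination of the benzylic palladium alkoxide and ahead of S–O cleavage of the triflate; the bulky electron-rich ligand, the steric compression from the two ortho neighbours (C8 prenyl and the C4a side chain) and the tether favour the former, while a weak base in toluene keeps free alkoxide, and with it silyl migration and attack on sulfur, low. Both methoxy groups are meta to C8a and so do not slow oxidative addition by resonance donation, and the prenyl alkene cannot intercept the arylpalladium species because carbopalladation would demand a four-membered ring or a 5-endo closure.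

Step 9
Reactants: 13 (2R)-4-(tert-butyldimethylsilyloxy)-5,7-dimethoxy-8-(3-methylbut-2-en-1-yl)flavan
Product: 14 (2R)-5,7-dimethoxy-8-(3-methylbut-2-en-1-yl)flavan-4-ol (both C4 epimers)
Conditions: TBAF, THF, 0 °C to rt
Reagents that add atoms: none
Why: Fluoride-mediated desilylation driven by the strong Si–F bond, safe here because the flavan has no carbonyl group yet and thus no base-induced ring opening at C2 is possible.

Step 10
Reactants: 14 (2R)-5,7-dimethoxy-8-(3-methylbut-2-en-1-yl)flavan-4-ol
Product: 15 (2R)-5,7-dimethoxy-8-(3-methylbut-2-en-1-yl)flavanone (target)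
Conditions: Dess–Martin periodinane, NaHCO3, CH2Cl2, 0 °C to rt
Reagents that add atoms: none
Why: Dess–Martin oxidation of a secondary benzylic alcohol, which merges both C4 epimers into the one ketone and, being buffered and non-basic, avoids the retro-oxa-Michael opening to the chalcone that would racemise C2, and spares the prenyl alkene.

**Compound list**
1 | 2-hydroxy-4,6-dimethoxybenzaldehyde | COc1cc(O)c(C=O)c(OC)c1 | starting material
2 | 3-chloro-3-methylbut-1-yne | CC(C)(Cl)C#C | starting material
3 | 2,4-dimethoxy-6-[(2-methylbut-3-yn-2-yl)oxy]benzaldehyde | COc1cc(OC(C)(C)C#C)c(C=O)c(OC)c1 | intermediate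
4 | 2,4-dimethoxy-6-[(2-methylbut-3-en-2-yl)oxy]benzaldehyde | COc1cc(OC(C)(C)C=C)c(C=O)c(OC)c1 | intermediate
5 | rac-2,4-dimethoxy-5-(3-methylbut-2-en-1-yl)-6-oxocyclohexa-1,3-diene-1-carbaldehyde (Claisen dienone, not isolated) | O=CC1=C(OC)C=C(OC)C(CC=C(C)C)C1=O | intermediate
6 | 2-hydroxy-4,6-dimethoxy-3-(3-methylbut-2-en-1-yl)benzaldehyde | COc1cc(OC)c(C=O)c(O)c1CC=C(C)C | intermediate
7 | 2-formyl-3,5-dimethoxy-6-(3-methylbut-2-en-1-yl)phenyl trifluoromethanesulfonate | COc1cc(OC)c(C=O)c(OS(=O)(=O)C(F)(F)F)c1CC=C(C)C | intermediate
8 | acetophenone | CC(=O)c1ccccc1 | starting material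
9 | lithium 1-phenylethenolate (lithium enolate, not isolated) | C=C([O-])c1ccccc1.[Li+] | intermediate
10 | rac-2-(1-hydroxy-3-oxo-3-phenylpropyl)-3,5-dimethoxy-6-(3-methylbut-2-en-1-yl)phenyl trifluoromethanesulfonate | COc1cc(OC)c(C(O)CC(=O)c2ccccc2)c(OS(=O)(=O)C(F)(F)F)c1CC=C(C)C | intermediate
11 | rac-2-[1-(tert-butyldimethylsilyloxy)-3-oxo-3-phenylpropyl]-3,5-dimethoxy-6-(3-methylbut-2-en-1-yl)phenyl trifluoromethanesulfonate | COc1cc(OC)c(C(CC(=O)c2ccccc2)O[Si](C)(C)C(C)(C)C)c(OS(=O)(=O)C(F)(F)F)c1CC=C(C)C | intermediate
12 | 2-[(3R)-1-(tert-butyldimethylsilyloxy)-3-hydroxy-3-phenylpropyl]-3,5-dimethoxy-6-(3-methylbut-2-en-1-yl)phenyl trifluoromethanesulfonate, both epimers at the silyloxy carbon | COc1cc(OC)c(C(O[Si](C)(C)C(C)(C)C)C[C@@H](O)c2ccccc2)c(OS(=O)(=O)C(F)(F)F)c1CC=C(C)C | intermediate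
13 | (2R)-4-(tert-butyldimethylsilyloxy)-5,7-dimethoxy-8-(3-methylbut-2-en-1-yl)flavan, both C4 epimers | COc1cc(OC)c2c(c1CC=C(C)C)O[C@@H](c1ccccc1)CC2O[Si](C)(C)C(C)(C)C | intermediate
14 | (2R)-5,7-dimethoxy-8-(3-methylbut-2-en-1-yl)flavan-4-ol, both C4 epimers | COc1cc(OC)c2c(c1CC=C(C)C)O[C@@H](c1ccccc1)CC2O | intermediate
15 | (2R)-5,7-dimethoxy-8-(3-methylbut-2-en-1-yl)-2-phenyl-2,3-dihydro-4H-chromen-4-one | COc1cc(OC)c2c(c1CC=C(C)C)O[C@@H](c1ccccc1)CC2=O | target

Total step count: 10
Longest linear sequence: 10 steps (from 1)

**Steps most likely to fail**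

1. **Step 8.**
   - What may go wrong:
     - β-hydride elimination at the benzylic palladium alkoxide, with net reduction at C8a
     - sluggish oxidative addition at the doubly flanked carbon
     - S–O cleavage of the sulfonate by carbonate
     - migration of the silyl group from the C4 oxygen to the C2 oxygen
   - Fallback: ring C is closed from its other end, at O1–C2, by a Mitsunobu etherification with inversion. The fallback sets out from 11 and comes back to the route at 13. Reduction of 11 as in step 7, but with (R)-2-methyl-CBS-oxazaborolidine, should give 2-[(3S)-1-(tert-butyldimethylsilyloxy)-3-hydroxy-3-phenylpropyl]-3,5-dimethoxy-6-(3-methylbut-2-en-1-yl)phenyl trifluoromethanesulfonate F1. Cleavage of the aryl sulfonate at sulfur with Et4NOH in dioxane at rt should free 2-[(3S)-1-(tert-butyldimethylsilyloxy)-3-hydroxy-3-phenylpropyl]-3,5-dimethoxy-6-(3-methylbut-2-en-1-yl)phenol F2. With PPh3 and DIAD in toluene at 0 °C the phenol oxygen should then displace the activated benzylic oxygen with inversion, which gives the (2R) series of 13.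

2. **Step 7.**
   - What may go wrong:
     - poor facial selectivity for the mismatched enantiomer of the racemic ketone
     - competing hydroboration of the prenyl alkene
     - Lewis-acid-induced ionisation of the electron-rich benzylic silyl ether
   - Fallback: the boron hydride is replaced by Noyori asymmetric transfer hydrogenation, a metal–ligand bifunctional hydride transfer. The fallback sets out from 11 and comes back at 12. The conditions are RuCl[(R,R)-TsDPEN](p-cymene) and the HCO2H–Et3N azeotrope in EtOAc at rt. This reaction does not touch isolated alkenes. Its sense of induction is governed by the contact of the phenyl ring with the arene ligand, that is, by the side of the ketone remote from C4. It should give the (R)-carbinol. No compound outside the list is made (entry F0).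

3. **Step 5.**
   - What may go wrong:
     - reversal of the addition to the hindered, electron-rich aldehyde
     - dehydration of the adduct
     - transfer of the sulfonyl group to the neighbouring alkoxide before the quench
   - Fallback: the aldol is reached without an enolate addition, by olefination followed by conjugate borylation and oxidation. The fallback sets out from 7 and comes back at 10. Horner–Wadsworth–Emmons reaction of 7 with diethyl (2-oxo-2-phenylethyl)phosphonate (LiCl, DBU, MeCN, rt) should give 3,5-dimethoxy-6-(3-methylbut-2-en-1-yl)-2-[(1E)-3-oxo-3-phenylprop-1-en-1-yl]phenyl trifluoromethanesulfonate F3. Copper-catalysed β-borylation (CuCl, DPEphos, NaOt-Bu cat., B2pin2, MeOH, THF, rt) should give rac-3,5-dimethoxy-6-(3-methylbut-2-en-1-yl)-2-[3-oxo-3-phenyl-1-(4,4,5,5-tetramethyl-1,3,2-dioxaborolan-2-yl)propyl]phenyl trifluoromethanesulfonate F4. Oxidation of the C–B bond with NaBO3·4H2O in THF–H2O at rt should then deliver 10.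

**Further compounds**
F1 | step 8 | 2-[(3S)-1-(tert-butyldimethylsilyloxy)-3-hydroxy-3-phenylpropyl]-3,5-dimethoxy-6-(3-methylbut-2-en-1-yl)phenyl trifluoromethanesulfonate | COc1cc(OC)c(C(O[Si](C)(C)C(C)(C)C)C[C@H](O)c2ccccc2)c(OS(=O)(=O)C(F)(F)F)c1CC=C(C)C
F2 | step 8 | 2-[(3S)-1-(tert-butyldimethylsilyloxy)-3-hydroxy-3-phenylpropyl]-3,5-dimethoxy-6-(3-methylbut-2-en-1-yl)phenol | COc1cc(OC)c(C(O[Si](C)(C)C(C)(C)C)C[C@H](O)c2ccccc2)c(O)c1CC=C(C)C
F0 | step 7 | none | none
F3 | step 5 | 3,5-dimethoxy-6-(3-methylbut-2-en-1-yl)-2-[(1E)-3-oxo-3-phenylprop-1-en-1-yl]phenyl trifluoromethanesulfonate | COc1cc(OC)c(/C=C/C(=O)c2ccccc2)c(OS(=O)(=O)C(F)(F)F)c1CC=C(C)C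
F4 | step 5 | rac-3,5-dimethoxy-6-(3-methylbut-2-en-1-yl)-2-[3-oxo-3-phenyl-1-(4,4,5,5-tetramethyl-1,3,2-dioxaborolan-2-yl)propyl]phenyl trifluoromethanesulfonate | COc1cc(OC)c(C(CC(=O)c2ccccc2)B2OC(C)(C)C(C)(C)O2)c(OS(=O)(=O)C(F)(F)F)c1CC=C(C)C
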